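The bridge between ring A (the 3-hydroxyphenyl ring) and ring B (the para-phenylene ring) is cut at the bond from the bridge CH2 to C1 of ring B, the carbon para to the diaryl-ether oxygen. The key step is a B-alkyl Suzuki–Miyaura coupling. Anti-Markovnikov hydroboration turns the vinyl group of 3-vinylanisole into the two sp3 bridge carbons, and the terminal one is joined to ring B in the same flask. The precursor is an aryl chloride that already holds rings B, C and D as a tri-O-methyl ether. It is built from a bromo/chloro-differentiated diaryl ether by a first, bromide-selective coupling of the same type. Global demethylation then gives the target.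

Key step: step 4

Remark on the chemistry: the target has no stereocentre and no stereogenic double bond, so it is achiral and no step needs stereocontrol. Ring C is the trisubstituted phenol ring that carries the ether oxygen, and ring D is the catechol ring.

Step 1
Reactants: 1 5-bromo-2-methoxyphenol; 2 (4-chlorophenyl)boronic acid
Product: 3 4-bromo-2-(4-chlorophenoxy)-1-methoxybenzene
Conditions: Cu(OAc)2 (1 equiv), pyridine, 4 Å MS, CH2Cl2, O2 (balloon), rt
Reagents that add atoms: none
Why: Chan–Lam–Evans oxidative O-arylation, in which the phenoxide of 1 and the aryl group of 2 meet on copper and a Cu(III) aryl phenoxide should eliminate the diaryl ether at room temperature, O2 returning copper to Cu(II), while the C–Br and C–Cl bonds are inert to copper under these conditions.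

Step 2
Reactants: 4 2,3-dimethoxybenzaldehyde
Product: 5 1-ethenyl-2,3-dimethoxybenzene (2,3-dimethoxystyrene)
Conditions: Ph3PCH3Br, KOtBu, THF, 0 °C → rt
Reagents that add atoms: methyltriphenylphosphonium bromide, C[P+](c1ccccc1)(c1ccccc1)c1ccccc1.[Br-]
Why: Wittig methylenation, in which the non-stabilised ylide formed in the flask should add to the aldehyde and collapse through the oxaphosphetane to the terminal alkene, with no stereochemical issue.

Step 3
Reactants: 5 1-ethenyl-2,3-dimethoxybenzene; 3 4-bromo-2-(4-chlorophenoxy)-1-methoxybenzene
Product: 7 2-(4-chlorophenoxy)-4-[2-(2,3-dimethoxyphenyl)ethyl]-1-methoxybenzene, via ring-D alkylborane 6 (not isolated)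
Conditions: 9-BBN-H, THF, 0 °C → rt; then 3, Pd(dppf)Cl2·CH2Cl2 (3 mol%), 3 M aq. NaOH, THF, 60 °C
Reagents that add atoms: 9-BBN-H, B1C2CCCC1CCC2 (adds B and the C8H14 cage to intermediate 6; only one H of it remains in 7)
Why: B-alkyl Suzuki–Miyaura coupling, in which 9-BBN should place boron on the terminal vinyl carbon and the hydroxide-activated borane should transfer its primary alkyl group to the arylpalladium bromide formed selectively at C–Br, since Pd(dppf) does not insert into the C–Cl bond of ring B at 60 °C.

Step 4
Reactants: 8 1-ethenyl-3-methoxybenzene (3-vinylanisole); 7 2-(4-chlorophenoxy)-4-[2-(2,3-dimethoxyphenyl)ethyl]-1-methoxybenzene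
Product: 10 4-[2-(2,3-dimethoxyphenyl)ethyl]-1-methoxy-2-[4-[2-(3-methoxyphenyl)ethyl]phenoxy]benzene, via ring-A alkylborane 9 (not isolated)
Conditions: 9-BBN-H, THF, 0 °C → rt; then 7, Pd(OAc)2 (2 mol%), SPhos (4 mol%), K3PO4·H2O, THF, 65 °C
Reagents that add atoms: 9-BBN-H, B1C2CCCC1CCC2 (adds B and the C8H14 cage to intermediate 9; only one H of it remains in 10)
Why: This is a B-alkyl Suzuki–Miyaura coupling of an aryl chloride, a known reaction type under Pd/dialkylbiarylphosphine catalysis. Syn addition of the B–H bond of 9-BBN to the vinyl group of 8 should put boron on the terminal carbon for steric reasons and give the primary alkylborane 9. Pd(0)/SPhos should insert into the only remaining carbon–halogen bond of 7, the C–Cl bond at C1 of ring B, and the phosphate/water-activated borate should transfer the primary 2-arylethyl group in preference to the secondary bicyclic B–C bonds. Reductive elimination, made fast by the bulky electron-rich ligand, should outrun β-hydride elimination and forge the CH2–aryl bond. No ring is closed and no stereocentre is formed. The selectivity needed is regiochemical (linear, not branched, borane) and chemoselective (C–Cl only), secured by the bulk of 9-BBN and by the absence of any other halide, free OH or alkene in 7.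

Step 5
Reactants: 10 4-[2-(2,3-dimethoxyphenyl)ethyl]-1-methoxy-2-[4-[2-(3-methoxyphenyl)ethyl]phenoxy]benzene
Product: 11 3-[2-[4-hydroxy-3-[4-[2-(3-hydroxyphenyl)ethyl]phenoxy]phenyl]ethyl]benzene-1,2-diol (target)
Conditions: BBr3 (8 equiv), CH2Cl2, −78 °C → rt; then ice/H2O, under argon
Reagents that add atoms: none
Why: Lewis-acid ether cleavage with BBr3, in which each of the four aryl methyl ethers should coordinate boron and lose its methyl group to bromide by SN2, the aryloxyboranes being hydrolysed on work-up, whereas the diaryl ether (no sp3 carbon on oxygen) and the two ethano bridges should survive.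

Compound list
1 | 5-bromo-2-methoxyphenol | COc1ccc(Br)cc1O | starting material
2 | (4-chlorophenyl)boronic acid | OB(O)c1ccc(Cl)cc1 | starting material
3 | 4-bromo-2-(4-chlorophenoxy)-1-methoxybenzene | COc1ccc(Br)cc1Oc1ccc(Cl)cc1 | intermediate
4 | 2,3-dimethoxybenzaldehyde | COc1cccc(C=O)c1OC | starting material
5 | 1-ethenyl-2,3-dimethoxybenzene | COc1cccc(C=C)c1OC | intermediate
6 | 9-[2-(2,3-dimethoxyphenyl)ethyl]-9-borabicyclo[3.3.1]nonane | COc1cccc(CCB2C3CCCC2CCC3)c1OC | intermediate
7 | 2-(4-chlorophenoxy)-4-[2-(2,3-dimethoxyphenyl)ethyl]-1-methoxybenzene | COc1ccc(CCc2cccc(OC)c2OC)cc1Oc1ccc(Cl)cc1 | intermediate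
8 | 1-ethenyl-3-methoxybenzene (3-vinylanisole) | COc1cccc(C=C)c1 | starting material
9 | 9-[2-(3-methoxyphenyl)ethyl]-9-borabicyclo[3.3.1]nonane | COc1cccc(CCB2C3CCCC2CCC3)c1 | intermediate
10 | 4-[2-(2,3-dimethoxyphenyl)ethyl]-1-methoxy-2-[4-[2-(3-methoxyphenyl)ethyl]phenoxy]benzene | COc1cccc(CCc2ccc(Oc3cc(CCc4cccc(OC)c4OC)ccc3OC)cc2)c1 | intermediate
11 | 3-[2-[4-hydroxy-3-[4-[2-(3-hydroxyphenyl)ethyl]phenoxy]phenyl]ethyl]benzene-1,2-diol | Oc1cccc(CCc2ccc(Oc3cc(CCc4cccc(O)c4O)ccc3O)cc2)c1 | target

Total step count: 5. Longest linear sequence: 4 steps (step 1 or step 2, then steps 3, 4 and 5).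

Steps most likely to fail

Step 4 (key step). Oxidative addition of palladium into the electron-rich, para-aryloxy-substituted C–Cl bond may be slow, so that the alkylborane is consumed by β-hydride elimination or protodeboronation before it couples. The fallback is a nickel-catalysed Kumada–Corriu coupling that sets out from 7 and comes back to the route at 10. Commercial 1-(2-bromoethyl)-3-methoxybenzene and magnesium turnings in THF would give [2-(3-methoxyphenyl)ethyl]magnesium bromide F1. Added to 7 and NiCl2(dppp) (THF, 0 °C → 50 °C), this should give 10 directly, because Ni(0) inserts readily into aryl chlorides and 7 holds no group that a Grignard reagent attacks.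

Step 1. Ligand exchange at copper may be sluggish with the ortho-methoxy-hindered phenol, while the boronic acid is used up by protodeboronation, oxidation to the phenol and homocoupling. The fallback replaces the oxidative copper coupling by SNAr chemistry; it sets out from 1 and comes back at 3. Compound 1 with 1-fluoro-4-nitrobenzene and K2CO3 in DMF at 80 °C should give 4-bromo-1-methoxy-2-(4-nitrophenoxy)benzene F2. Iron powder and NH4Cl in EtOH/H2O at 80 °C should reduce the nitro group without touching the C–Br bond and give 4-(5-bromo-2-methoxyphenoxy)aniline F3. A Sandmeyer chlorination (t-BuONO, CuCl2, MeCN, 0 °C → 60 °C) should then give 3.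

Step 3. The alkylpalladium intermediate may undergo β-hydride elimination, which returns styrene 5 and hydrodebrominated arene, or halogen discrimination may be lost under forcing conditions. The fallback avoids an alkyl–palladium species; it sets out from 3 (and 5) and comes back at 7. A Mizoroki–Heck reaction of 3 with 5 (Pd(OAc)2, P(o-tol)3, NaOAc, DMF, 110 °C) should engage only the C–Br bond and give (E)-2-(4-chlorophenoxy)-4-[2-(2,3-dimethoxyphenyl)ethenyl]-1-methoxybenzene F4. Diimide reduction (TsNHNH2, NaOAc, THF/H2O, reflux) should then saturate the stilbene double bond without hydrogenolysis of the C–Cl bond and give 7.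

Further compounds
F1 | step 4 | [2-(3-methoxyphenyl)ethyl]magnesium bromide | COc1cccc(CC[Mg]Br)c1
F2 | step 1 | 4-bromo-1-methoxy-2-(4-nitrophenoxy)benzene | COc1ccc(Br)cc1Oc1ccc([N+](=O)[O-])cc1
F3 | step 1 | 4-(5-bromo-2-methoxyphenoxy)aniline | COc1ccc(Br)cc1Oc1ccc(N)cc1
F4 | step 3 | (E)-2-(4-chlorophenoxy)-4-[2-(2,3-dimethoxyphenyl)ethenyl]-1-methoxybenzene | COc1ccc(/C=C/c2cccc(OC)c2OC)cc1Oc1ccc(Cl)cc1
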